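**Retrosynthetic overview**
- Target ⇒ (R)-1,1-diacetyl-2-(3,4-dimethoxyphenyl)cyclohex-3-ene + 2 vanillin (two-fold Claisen–Schmidt; both feruloyl arms go on last).
- Ring C3=C4 alkene ⇒ CO2 extrusion from a cis-fused cyclohexane/β-lactone bicycle (the alkene is carried as a β-lactone).
- Bicycle ⇒ one-pot Michael–aldol–β-lactonisation of 3-(3-oxopropyl)pentane-2,4-dione with 3,4-dimethoxycinnamoyl chloride under a chiral isothiourea. The Michael event makes the C1–C2 bond and sets the stereocentre, the aldol makes the C3–C4 bond, and lactonisation closes the second ring.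
- Keto-aldehyde ⇒ acetylacetone + acrolein; acid chloride ⇒ 3,4-dimethoxycinnamic acid.
- Ring order: the three arenes are bought; the cyclohexane and β-lactone rings form together in the cascade; the β-lactone is then expelled as CO2.

Assumption: the target's single stereocentre is read from the SMILES as (R) (CIP order C1 > aryl > C3 > H); all intermediates are drawn in that series.

**Step 1**
Reactants: 1 acetylacetone (pentane-2,4-dione); 2 acrolein (prop-2-enal)
Product: 3 3-(3-oxopropyl)pentane-2,4-dione (4-acetyl-5-oxohexanal)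
Conditions: 1 (1.5 equiv), Et3N (5 mol %), CH2Cl2, 0 °C → rt
Reagents that add atoms: none
Why: Amine-catalysed Michael addition of the acetylacetone enolate to acrolein, with excess 1 favouring mono-addition; no stereocentre is formed.

**Step 2**
Reactants: 4 (E)-3,4-dimethoxycinnamic acid
Product: 5 (E)-3-(3,4-dimethoxyphenyl)prop-2-enoyl chloride
Conditions: (COCl)2 (1.2 equiv), DMF (cat.), CH2Cl2, 0 °C → rt; concentrate, use crude
Reagents that add atoms: oxalyl chloride, ClC(=O)C(=O)Cl
Why: DMF-catalysed (Vilsmeier-type) acid chloride formation; the E-alkene and aryl ethers are inert.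

**Step 3**
Reactants: 3 3-(3-oxopropyl)pentane-2,4-dione; 5 (E)-3-(3,4-dimethoxyphenyl)prop-2-enoyl chloride
Product: 7 (1S,2R,6R)-3,3-diacetyl-2-(3,4-dimethoxyphenyl)-7-oxabicyclo[4.2.0]octan-8-one, via lithium (Z)-3-acetyl-6-oxohex-2-en-2-olate 6 (not isolated)
Conditions: LiHMDS (1.0 equiv), THF, −78 °C; then 5 (1.2 equiv), (2S,3R)-HyperBTM (20 mol %), DBU (1.0 equiv), −78 °C → rt
Reagents that add atoms: lithium bis(trimethylsilyl)amide, [Li+].C[Si](C)(C)[N-][Si](C)(C)C (supplies the Li of 6 only)
Why: Proposed new method: a nucleophile-catalysed Michael–aldol–β-lactonisation cascade extended to a 2-alkyl-1,3-diketone donor with an aldehyde acceptor arm, in which 5 acylates the isothiourea to an s-cis, S···O-locked α,β-unsaturated acylammonium, enolate 6 attacks C-β on the Re face (anti to the catalyst's pseudo-axial phenyl) to set the aryl-bearing centre as (R), the resulting ammonium enolate closes the six-membered ring by aldol addition to the pendant CHO, and the cis-aldolate lactonises with catalyst release so that both rings form in one operation; the closest known reaction types are the isothiourea-catalysed Michael–aldol–lactonisation of keto-malonates with unsaturated acid chlorides and the Michael–lactonisation of 1,3-diketones with cinnamoyl ammonium ions.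

**Step 4**
Reactants: 7 (1S,2R,6R)-3,3-diacetyl-2-(3,4-dimethoxyphenyl)-7-oxabicyclo[4.2.0]octan-8-one
Product: 8 1,1'-[(2R)-2-(3,4-dimethoxyphenyl)cyclohex-3-ene-1,1-diyl]di(ethan-1-one)
Conditions: DMF, 150 °C, 1–2 h (−CO2)
Reagents that add atoms: none
Why: Thermal retro-[2+2] decarboxylation of the cis-fused β-lactone, a stereospecific syn extrusion that replaces the two sacrificial lactone stereocentres by the C3=C4 ring alkene while the non-enolisable C2 centre is untouched.

**Step 5**
Reactants: 8 1,1'-[(2R)-2-(3,4-dimethoxyphenyl)cyclohex-3-ene-1,1-diyl]di(ethan-1-one); 9 vanillin (4-hydroxy-3-methoxybenzaldehyde)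
Product: 10 (2E,2'E)-1,1'-[(2R)-2-(3,4-dimethoxyphenyl)cyclohex-3-ene-1,1-diyl]bis[3-(4-hydroxy-3-methoxyphenyl)prop-2-en-1-one] (CNP0213153.1)
Conditions: 9 (2.5 equiv), BF3·OEt2 (cat., 0.5 equiv per C=O), 1,4-dioxane, rt → 40 °C
Reagents that add atoms: none
Why: Lewis-acid-mediated double Claisen–Schmidt (crossed aldol) condensation in which only the two acetyl CH3 groups can enolise, BF3 tolerates the free phenols and avoids the hydroxide-induced retro-Claisen cleavage of 2,2-disubstituted 1,3-diketones, dehydration gives the E-enones, and C2 cannot epimerise.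

**Compound list**
1 | acetylacetone (pentane-2,4-dione) | CC(=O)CC(C)=O | starting material
2 | acrolein (prop-2-enal) | C=CC=O | starting material
3 | 3-(3-oxopropyl)pentane-2,4-dione (4-acetyl-5-oxohexanal) | CC(=O)C(CCC=O)C(C)=O | intermediate
4 | (E)-3,4-dimethoxycinnamic acid | COc1ccc(/C=C/C(=O)O)cc1OC | starting material
5 | (E)-3-(3,4-dimethoxyphenyl)prop-2-enoyl chloride | COc1ccc(/C=C/C(=O)Cl)cc1OC | intermediate
6 | lithium (Z)-3-acetyl-6-oxohex-2-en-2-olate (lithium enolate of 3) | [Li+].C/C([O-])=C(\CCC=O)C(C)=O | intermediate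
7 | (1S,2R,6R)-3,3-diacetyl-2-(3,4-dimethoxyphenyl)-7-oxabicyclo[4.2.0]octan-8-one (cis-fused cyclohexane/β-lactone, aryl trans to the lactone carbonyl; either cis-fused C1/C6 diastereomer converges in step 4) | O=C1O[C@@H]2CCC(C(C)=O)(C(C)=O)[C@@H](c3ccc(OC)c(OC)c3)[C@H]12 | intermediate
8 | 1,1'-[(2R)-2-(3,4-dimethoxyphenyl)cyclohex-3-ene-1,1-diyl]di(ethan-1-one) | CC(=O)C1(C(C)=O)CCC=C[C@@H]1c1ccc(OC)c(OC)c1 | intermediate
9 | vanillin (4-hydroxy-3-methoxybenzaldehyde) | COc1cc(C=O)ccc1O | starting material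
10 | (2E,2'E)-1,1'-[(2R)-2-(3,4-dimethoxyphenyl)cyclohex-3-ene-1,1-diyl]bis[3-(4-hydroxy-3-methoxyphenyl)prop-2-en-1-one] | COc1cc(/C=C/C(=O)C2(C(=O)/C=C/c3ccc(O)c(OC)c3)CCC=C[C@@H]2c2ccc(OC)c(OC)c2)ccc1O | target

**Totals**
Total steps: 5. Longest linear sequence: 4 (steps 1, 3, 4, 5).

**Three steps most likely to fail**

Step 3 is the riskiest. The hindered, stabilised diketonate may add only slowly to the electron-rich cinnamoyl ammonium ion (O-acylation competing). The aldol–lactonisation onto an aldehyde to form a six-membered ring is also untested for this donor class. The sense of induction rests on the isothiourea model and should be checked on the first run. The fallback abandons the β-lactone and builds the same cyclohexene by allylic alkylation and metathesis, setting out from 1 and 5 and returning at 8. Acetylacetone 1 is C-alkylated with 4-bromobut-1-ene (K2CO3, NaI cat., acetone, reflux) to 3-(but-3-en-1-yl)pentane-2,4-dione F1. Acid chloride 5 is reduced (NaBH4, THF, 0 °C) to (E)-3-(3,4-dimethoxyphenyl)prop-2-en-1-ol F2, which with ClCO2Me/pyridine gives (E)-3-(3,4-dimethoxyphenyl)allyl methyl carbonate F3. Iridium-catalysed branched-selective asymmetric allylic alkylation of F1 with F3 ([Ir(cod)Cl]2, Feringa-type phosphoramidite of the enantiomer giving the (R)-product, TBD, THF, rt) forms the quaternary carbon next to the new stereocentre in 3-(but-3-en-1-yl)-3-[(1R)-1-(3,4-dimethoxyphenyl)prop-2-en-1-yl]pentane-2,4-dione F4. Ring-closing metathesis (Grubbs II, CH2Cl2, 40 °C) then gives 8.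

Step 5 is the second risk. Acid-mediated double condensation on a hindered, non-chelating 2,2-disubstituted 1,3-diketone may stall at mono-condensation, or the acid may touch the ring alkene. The fallback replaces the condensation by a kinetic aldol/elimination sequence on protected vanillin, setting out from 8 and 9 and returning at 10. Vanillin 9 is silylated (TBSCl, imidazole, DMF) to 4-[(tert-butyldimethylsilyl)oxy]-3-methoxybenzaldehyde F6. Double deprotonation of 8 with LDA (2.2 equiv, THF, −78 °C) and addition to F6 gives the bis-aldol 1,1'-[(2R)-2-(3,4-dimethoxyphenyl)cyclohex-3-ene-1,1-diyl]bis{3-[4-(tert-butyldimethylsilyloxy)-3-methoxyphenyl]-3-hydroxypropan-1-one} F7, a carbinol-epimer mixture that is of no consequence. MsCl/Et3N followed by DBU eliminates to the bis-TBS ether of the target, (2E,2'E)-1,1'-[(2R)-2-(3,4-dimethoxyphenyl)cyclohex-3-ene-1,1-diyl]bis{3-[4-(tert-butyldimethylsilyloxy)-3-methoxyphenyl]prop-2-en-1-one} F8. TBAF/AcOH (THF, 0 °C) gives 10.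

Step 4 is the third risk. A β-lactone with only secondary alkyl carbons may need temperatures at which the gem-diacetyl compound degrades. The fallback replaces the thermal syn extrusion by an ionic two-stage anti elimination, setting out from 7 and returning at 8. MgBr2·OEt2 (Et2O/CH2Cl2, rt) opens the lactone at C6 by SN2 attack of bromide with inversion to (1R,2S,6R)-5,5-diacetyl-2-bromo-6-(3,4-dimethoxyphenyl)cyclohexane-1-carboxylic acid F5. In F5 the bromide and carboxyl are trans and can become diaxial. NaHCO3 in DMF (40–60 °C) then triggers Grob-type decarboxylative elimination to 8 without touching C2.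

**Further compounds**
F1 | step 3 | 3-(but-3-en-1-yl)pentane-2,4-dione | CC(=O)C(CCC=C)C(C)=O
F2 | step 3 | (E)-3-(3,4-dimethoxyphenyl)prop-2-en-1-ol | OC/C=C/c1ccc(OC)c(OC)c1
F3 | step 3 | (E)-3-(3,4-dimethoxyphenyl)allyl methyl carbonate | COC(=O)OC/C=C/c1ccc(OC)c(OC)c1
F4 | step 3 | 3-(but-3-en-1-yl)-3-[(1R)-1-(3,4-dimethoxyphenyl)prop-2-en-1-yl]pentane-2,4-dione | CC(=O)C(CCC=C)(C(C)=O)[C@H](C=C)c1ccc(OC)c(OC)c1
F5 | step 4 | (1R,2S,6R)-5,5-diacetyl-2-bromo-6-(3,4-dimethoxyphenyl)cyclohexane-1-carboxylic acid | OC(=O)[C@@H]1[C@@H](Br)CCC(C(C)=O)(C(C)=O)[C@H]1c1ccc(OC)c(OC)c1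
F6 | step 5 | 4-[(tert-butyldimethylsilyl)oxy]-3-methoxybenzaldehyde | COc1cc(C=O)ccc1O[Si](C)(C)C(C)(C)C
F7 | step 5 | 1,1'-[(2R)-2-(3,4-dimethoxyphenyl)cyclohex-3-ene-1,1-diyl]bis{3-[4-(tert-butyldimethylsilyloxy)-3-methoxyphenyl]-3-hydroxypropan-1-one} (carbinol centres as a mixture) | COc1cc(C(O)CC(=O)C2(C(=O)CC(O)c3ccc(O[Si](C)(C)C(C)(C)C)c(OC)c3)CCC=C[C@@H]2c2ccc(OC)c(OC)c2)ccc1O[Si](C)(C)C(C)(C)C
F8 | step 5 | (2E,2'E)-1,1'-[(2R)-2-(3,4-dimethoxyphenyl)cyclohex-3-ene-1,1-diyl]bis{3-[4-(tert-butyldimethylsilyloxy)-3-methoxyphenyl]prop-2-en-1-one} | COc1cc(/C=C/C(=O)C2(C(=O)/C=C/c3ccc(O[Si](C)(C)C(C)(C)C)c(OC)c3)CCC=C[C@@H]2c2ccc(OC)c(OC)c2)ccc1O[Si](C)(C)C(C)(C)C
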